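The route rests on making two ring A bonds together: the bond from the ketone carbon of the 3-(4-methoxyphenyl)propanoyl chain to ring A, and the bond from the neighbouring ring A carbon to its hydroxyl oxygen. Acid 26 inserts its C(=O)–O bond across aryne 27 (oxygen arylation, then 1,3 oxygen-to-carbon acyl shift). This exploits the fact that in ring A the acylated carbon and one OH-bearing carbon are ortho, while the carbon para to that OH carries C1'. A phenol symmetric about the C1'-bearing carbon therefore gives one aryne, whose single flanking benzyloxy group fixes the orientation. Precursor 25 is the ortho-silyl aryl triflate of ring A carrying the finished C1'–C4' chain and rings B and C, all benzyl-protected.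

Key step: step 16

Remarks
- Labels: C1' is the diaryl methine, C2' and C3' the methyl-bearing carbons, C4' the benzylic CH2; ring A is the phloroglucinol ring, ring B the aryl group on C1', ring C the aryl group on C4'.
- The target SMILES corresponds to 1'R,2'R,3'S. With the chain ring A–C1'–C2'–C3'–C4' drawn zigzag, ring B and both methyl groups lie on the same side.
- Assumption: Rh(acac)(C2H4)2 with (R)-SEGPHOS is taken to give the 4R lactone 7; if the sense of induction on this substrate is the opposite one, (S)-SEGPHOS is used.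

Step 1
Reactants: 1 phloroglucinol; 2 ethyl propiolate
Product: 3 5,7-dihydroxy-2H-chromen-2-one (5,7-dihydroxycoumarin)
Conditions: ZnCl2, dioxane, 100 °C
Reagents that add atoms: none
Why: Pechmann-type condensation, in which the Lewis acid promotes addition of the threefold-symmetric, electron-rich arene to the propiolate and lactonisation with loss of ethanol, so only one coumarin can form.

Step 2
Reactants: 3 5,7-dihydroxycoumarin
Product: 4 5-hydroxy-7-(methoxymethoxy)-2H-chromen-2-one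
Conditions: MOMCl (1.05 equiv), K2CO3 (1.1 equiv), acetone, 0 °C → rt
Reagents that add atoms: chloromethyl methyl ether, COCCl
Why: Williamson etherification of the more acidic and less hindered 7-OH (its phenoxide is para-conjugated to the pyrone carbonyl, while 5-OH is peri to C4–H), run with one equivalent of electrophile so that 5-OH stays free.

Step 3
Reactants: 4 5-hydroxy-7-(methoxymethoxy)-2H-chromen-2-one
Product: 5 5-(benzyloxy)-7-(methoxymethoxy)-2H-chromen-2-one
Conditions: BnBr, K2CO3, DMF, 60 °C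
Reagents that add atoms: benzyl bromide, BrCc1ccccc1
Why: Williamson benzylation of the remaining phenol under carbonate conditions that leave the coumarin lactone and the MOM acetal intact.

Step 4
Reactants: 5 5-(benzyloxy)-7-(methoxymethoxy)-2H-chromen-2-one; 6 4-(benzyloxy)phenylboronic acid
Product: 7 (4R)-5-(benzyloxy)-4-[4-(benzyloxy)phenyl]-7-(methoxymethoxy)-3,4-dihydro-2H-chromen-2-one
Conditions: Rh(acac)(C2H4)2 (3 mol %), (R)-SEGPHOS (3.3 mol %), 6 (5 equiv), dioxane/H2O 10:1, 60 °C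
Reagents that add atoms: none
Why: Hayashi–Miyaura asymmetric 1,4-addition of an arylboronic acid to a coumarin, in which the chiral bisphosphine–arylrhodium species adds to one face of the C3=C4 bond and so sets C1' (4R), and water protonates the rhodium enolate.

Step 5
Reactants: 7 (4R)-5-(benzyloxy)-4-[4-(benzyloxy)phenyl]-7-(methoxymethoxy)-3,4-dihydro-2H-chromen-2-one
Product: 9 (3S,4R)-5-(benzyloxy)-4-[4-(benzyloxy)phenyl]-7-(methoxymethoxy)-3-methyl-3,4-dihydro-2H-chromen-2-one, via lithium enolate 8 (not isolated)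
Conditions: LiN(SiMe3)2 (1.05 equiv), THF, −78 °C; MeI, −78 → −50 °C
Reagents that add atoms: iodomethane, CI
Why: Substrate-controlled enolate alkylation, in which MeI approaches the lactone enolate anti to the C4 aryl group (held pseudoaxial by the peri 5-benzyloxy group) and gives the 3,4-trans lactone, setting C2'; the low temperature suppresses ketene-forming ring opening.

Step 6
Reactants: 9 (3S,4R)-5-(benzyloxy)-4-[4-(benzyloxy)phenyl]-7-(methoxymethoxy)-3-methyl-3,4-dihydro-2H-chromen-2-one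
Product: 10 (2S,3R)-3-[2-(benzyloxy)-6-hydroxy-4-(methoxymethoxy)phenyl]-3-[4-(benzyloxy)phenyl]-N-methoxy-N,2-dimethylpropanamide
Conditions: MeNH(OMe)·HCl, AlMe3, CH2Cl2, 0 °C → rt; cold dilute aq HCl
Reagents that add atoms: N,O-dimethylhydroxylamine hydrochloride, CNOC.Cl
Why: Aluminium-amide aminolysis of the aryl lactone (Weinreb amide synthesis) opens the ring without base, so C2' next to the carbonyl is not epimerised and the ring A phenol is released.

Step 7
Reactants: 10 (2S,3R)-3-[2-(benzyloxy)-6-hydroxy-4-(methoxymethoxy)phenyl]-3-[4-(benzyloxy)phenyl]-N-methoxy-N,2-dimethylpropanamide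
Product: 11 (2S,3R)-3-[2,6-bis(benzyloxy)-4-(methoxymethoxy)phenyl]-3-[4-(benzyloxy)phenyl]-N-methoxy-N,2-dimethylpropanamide
Conditions: BnBr, K2CO3, DMF, rt
Reagents that add atoms: benzyl bromide, BrCc1ccccc1
Why: Williamson benzylation of the liberated phenol, which makes ring A symmetric about the C1'-bearing carbon; the amide α-proton is too weakly acidic for carbonate.

Step 8
Reactants: 11 (2S,3R)-3-[2,6-bis(benzyloxy)-4-(methoxymethoxy)phenyl]-3-[4-(benzyloxy)phenyl]-N-methoxy-N,2-dimethylpropanamide; 12 4-(benzyloxy)benzyl chloride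
Product: 14 (3S,4R)-4-[2,6-bis(benzyloxy)-4-(methoxymethoxy)phenyl]-1,4-bis[4-(benzyloxy)phenyl]-3-methylbutan-2-one, via [4-(benzyloxy)benzyl]magnesium chloride 13 (not isolated)
Conditions: 12, Mg, Et2O, 0 °C (slow addition); then 11, THF, −20 → 0 °C; aq NH4Cl
Reagents that add atoms: none
Why: Weinreb ketone synthesis, in which the benzylic Grignard reagent adds once to the N-methoxy-N-methylamide and the ketone appears only on quench, so C3' arrives as a carbonyl already carrying C4' and ring C.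

Step 9
Reactants: 14 (3S,4R)-4-[2,6-bis(benzyloxy)-4-(methoxymethoxy)phenyl]-1,4-bis[4-(benzyloxy)phenyl]-3-methylbutan-2-one
Product: 15 (3S,4R)-4-[2,6-bis(benzyloxy)-4-(methoxymethoxy)phenyl]-2-[4-(benzyloxy)benzyl]-4-[4-(benzyloxy)phenyl]-3-methylbut-1-ene
Conditions: Cp2TiMe2 (3 equiv), toluene/THF, 70 °C, dark
Reagents that add atoms: dimethyltitanocene, [CH3-].[CH3-].[Ti+4].[cH-]1cccc1.[cH-]1cccc1
Why: Petasis methylenation is non-basic and free of Lewis acid, so the easily enolised benzyl ketone should become the 1,1-disubstituted alkene without epimerising C2' or cleaving the MOM group.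

Step 10
Reactants: 15 (3S,4R)-4-[2,6-bis(benzyloxy)-4-(methoxymethoxy)phenyl]-2-[4-(benzyloxy)benzyl]-4-[4-(benzyloxy)phenyl]-3-methylbut-1-ene
Product: 17 (2S,3S,4R)-4-[2,6-bis(benzyloxy)-4-(methoxymethoxy)phenyl]-2-[4-(benzyloxy)benzyl]-4-[4-(benzyloxy)phenyl]-3-methylbutan-1-ol, via B-alkyl-9-BBN adduct 16 (not isolated)
Conditions: 9-BBN, THF, 0 → 40 °C; then NaOH (3 M aq), H2O2 (30%), 0 °C → rt
Reagents that add atoms: hydrogen peroxide, OO
Why: Substrate-controlled hydroboration–oxidation, in which 9-BBN puts boron on the terminal carbon and delivers hydrogen to C3' from the face opposite the bulky diarylmethyl group in the conformer where C2'–H eclipses the alkene (allylic-strain control); this should set C3' with the hydroxymethyl group syn to the C2' methyl group in the zigzag C4'–C3'–C2'–C1'.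

Step 11
Reactants: 17 (2S,3S,4R)-4-[2,6-bis(benzyloxy)-4-(methoxymethoxy)phenyl]-2-[4-(benzyloxy)benzyl]-4-[4-(benzyloxy)phenyl]-3-methylbutan-1-ol
Product: 18 (2S,3S,4R)-4-[2,6-bis(benzyloxy)-4-(methoxymethoxy)phenyl]-2-[4-(benzyloxy)benzyl]-4-[4-(benzyloxy)phenyl]-3-methylbutyl 4-methylbenzenesulfonate
Conditions: TsCl, Et3N, DMAP (cat.), CH2Cl2, 0 °C → rt
Reagents that add atoms: 4-methylbenzenesulfonyl chloride, Cc1ccc(S(=O)(=O)Cl)cc1
Why: Sulfonylation of the only free hydroxyl, a primary alcohol, under standard amine-base conditions (tosylate formation).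

Step 12
Reactants: 18 (2S,3S,4R)-4-[2,6-bis(benzyloxy)-4-(methoxymethoxy)phenyl]-2-[4-(benzyloxy)benzyl]-4-[4-(benzyloxy)phenyl]-3-methylbutyl 4-methylbenzenesulfonate
Product: 19 1,3-bis(benzyloxy)-2-{(1R,2R,3S)-1,4-bis[4-(benzyloxy)phenyl]-2,3-dimethylbutyl}-5-(methoxymethoxy)benzene
Conditions: LiBHEt3, THF, 0 °C → rt
Reagents that add atoms: none
Why: SN2 displacement of the primary tosylate by hydride turns CH2OTs into the C3' methyl group without touching benzyl or MOM ethers or any stereocentre.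

Step 13
Reactants: 19 1,3-bis(benzyloxy)-2-{(1R,2R,3S)-1,4-bis[4-(benzyloxy)phenyl]-2,3-dimethylbutyl}-5-(methoxymethoxy)benzene
Product: 20 3,5-bis(benzyloxy)-4-{(1R,2R,3S)-1,4-bis[4-(benzyloxy)phenyl]-2,3-dimethylbutyl}phenol
Conditions: HCl (3 M aq), MeOH/THF, 45 °C
Reagents that add atoms: none
Why: Acid-catalysed acetal exchange with methanol removes the aryl MOM group as dimethoxymethane while the benzyl ethers survive, unmasking the phenol para to the C1'-bearing carbon.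

Step 14
Reactants: 20 3,5-bis(benzyloxy)-4-{(1R,2R,3S)-1,4-bis[4-(benzyloxy)phenyl]-2,3-dimethylbutyl}phenol
Product: 21 3,5-bis(benzyloxy)-4-{(1R,2R,3S)-1,4-bis[4-(benzyloxy)phenyl]-2,3-dimethylbutyl}-2-bromophenol
Conditions: NBS (1.0 equiv), CH2Cl2, −78 → −30 °C, dark
Reagents that add atoms: N-bromosuccinimide, O=C1CCC(=O)N1Br
Why: Electrophilic aromatic bromination ortho to the free phenol, where the two ortho positions are equivalent by symmetry and far more activated than any position of rings B and C, with one equivalent of reagent to hold the reaction at the monobromide.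

Step 15
Reactants: 21 3,5-bis(benzyloxy)-4-{(1R,2R,3S)-1,4-bis[4-(benzyloxy)phenyl]-2,3-dimethylbutyl}-2-bromophenol
Product: 25 3,5-bis(benzyloxy)-4-{(1R,2R,3S)-1,4-bis[4-(benzyloxy)phenyl]-2,3-dimethylbutyl}-2-(trimethylsilyl)phenyl trifluoromethanesulfonate, via aryl trimethylsilyl ether 22 (not isolated), via aryllithium 23 (not isolated), via lithium 2-silylphenoxide 24 (not isolated)
Conditions: (Me3Si)2NH, THF, 65 °C, then evaporate; n-BuLi, THF, −100 → −78 °C; Tf2O, −100 → −78 °C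
Reagents that add atoms: hexamethyldisilazane, C[Si](C)(C)N[Si](C)(C)C; trifluoromethanesulfonic anhydride, O=S(=O)(OS(=O)(=O)C(F)(F)F)C(F)(F)F
Why: O-silylation, bromine–lithium exchange and 1,3 oxygen-to-carbon silyl migration (retro-Brook rearrangement) give the ortho-silyl phenoxide, which Tf2O traps as the ortho-silylaryl triflate; exchange at −100 °C is faster than deprotonation of any benzylic position.

Step 16
Reactants: 25 3,5-bis(benzyloxy)-4-{(1R,2R,3S)-1,4-bis[4-(benzyloxy)phenyl]-2,3-dimethylbutyl}-2-(trimethylsilyl)phenyl trifluoromethanesulfonate; 26 3-(4-methoxyphenyl)propanoic acid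
Product: 29 1-{2,4-bis(benzyloxy)-3-{(1R,2R,3S)-1,4-bis[4-(benzyloxy)phenyl]-2,3-dimethylbutyl}-6-hydroxyphenyl}-3-(4-methoxyphenyl)propan-1-one, via aryne 27 (not isolated), via ortho-caesiated aryl ester 28 (not isolated)
Conditions: 26 (2 equiv), CsF (5 equiv), THF, 125 °C, sealed tube
Reagents that add atoms: none
Why: Fluoride attacks silicon and expels triflate to give aryne 27; the caesium carboxylate of 26 (fluoride also serves as the base) bonds through oxygen to the aryne terminus that has a C–H neighbour, and the aryl anion 28 so formed closes onto its own ester carbonyl in a four-centre step and reopens as the ortho-acyl phenoxide, which is protonated to 29. The closest known reaction type is the insertion of arynes into the C–O bond of carboxylic acids to give ortho-hydroxyaryl ketones, here extended to a tetrasubstituted aryne. No ring is closed and no stereocentre is created, and C1', C2' and C3' are not at risk because nothing acidic or strongly basic at carbon is present. The selectivity needed is the orientation of addition: an alkoxy-substituted aryne is bent so that the distal carbon is the more electrophilic one and the developing carbanion is inductively stabilised beside oxygen, so the one benzyloxy neighbour puts the new oxygen meta and the acyl group ortho to it, and the symmetry of phenol 20 guarantees that only this aryne can arise. Because fluoride alone drives the acylation, no Lewis acid is present that could ionise the ring A–C1' bond.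

Step 17
Reactants: 29 1-{2,4-bis(benzyloxy)-3-{(1R,2R,3S)-1,4-bis[4-(benzyloxy)phenyl]-2,3-dimethylbutyl}-6-hydroxyphenyl}-3-(4-methoxyphenyl)propan-1-one
Product: 30 1-{3-[(1R,2R,3S)-1,4-bis(4-hydroxyphenyl)-2,3-dimethylbutyl]-2,4,6-trihydroxyphenyl}-3-(4-methoxyphenyl)propan-1-one
Conditions: H2 (1 atm), palladium on carbon (Pd/C, 10 wt %), EtOAc/MeOH, rt
Reagents that add atoms: none
Why: Palladium-catalysed hydrogenolysis should cleave all four O-benzyl groups under neutral conditions, while the hydrogen-bonded aryl ketone and the oxygen-free benzylic carbons C1' and C4' are not reduced at atmospheric pressure.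

Compound list
1 | phloroglucinol | Oc1cc(O)cc(O)c1 | starting material
2 | ethyl propiolate | C#CC(=O)OCC | starting material
3 | 5,7-dihydroxy-2H-chromen-2-one | O=c1ccc2c(O)cc(O)cc2o1 | intermediate
4 | 5-hydroxy-7-(methoxymethoxy)-2H-chromen-2-one | O=c1ccc2c(O)cc(OCOC)cc2o1 | intermediate
5 | 5-(benzyloxy)-7-(methoxymethoxy)-2H-chromen-2-one | O=c1ccc2c(OCc3ccccc3)cc(OCOC)cc2o1 | intermediate
6 | 4-(benzyloxy)phenylboronic acid | OB(O)c1ccc(OCc2ccccc2)cc1 | starting material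
7 | (4R)-5-(benzyloxy)-4-[4-(benzyloxy)phenyl]-7-(methoxymethoxy)-3,4-dihydro-2H-chromen-2-one | O=C1C[C@H](c2ccc(OCc3ccccc3)cc2)c2c(OCc3ccccc3)cc(OCOC)cc2O1 | intermediate
8 | lithium (4R)-5-(benzyloxy)-4-[4-(benzyloxy)phenyl]-7-(methoxymethoxy)-4H-chromen-2-olate | [Li+].[O-]C1=C[C@H](c2ccc(OCc3ccccc3)cc2)c2c(OCc3ccccc3)cc(OCOC)cc2O1 | intermediate
9 | (3S,4R)-5-(benzyloxy)-4-[4-(benzyloxy)phenyl]-7-(methoxymethoxy)-3-methyl-3,4-dihydro-2H-chromen-2-one (3,4-trans) | O=C1[C@@H](C)[C@H](c2ccc(OCc3ccccc3)cc2)c2c(OCc3ccccc3)cc(OCOC)cc2O1 | intermediate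
10 | (2S,3R)-3-[2-(benzyloxy)-6-hydroxy-4-(methoxymethoxy)phenyl]-3-[4-(benzyloxy)phenyl]-N-methoxy-N,2-dimethylpropanamide | CON(C)C(=O)[C@@H](C)[C@H](c1ccc(OCc2ccccc2)cc1)c1c(O)cc(OCOC)cc1OCc1ccccc1 | intermediate
11 | (2S,3R)-3-[2,6-bis(benzyloxy)-4-(methoxymethoxy)phenyl]-3-[4-(benzyloxy)phenyl]-N-methoxy-N,2-dimethylpropanamide | CON(C)C(=O)[C@@H](C)[C@H](c1ccc(OCc2ccccc2)cc1)c1c(OCc2ccccc2)cc(OCOC)cc1OCc1ccccc1 | intermediate
12 | 4-(benzyloxy)benzyl chloride | ClCc1ccc(OCc2ccccc2)cc1 | starting material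
13 | [4-(benzyloxy)benzyl]magnesium chloride | Cl[Mg]Cc1ccc(OCc2ccccc2)cc1 | intermediate
14 | (3S,4R)-4-[2,6-bis(benzyloxy)-4-(methoxymethoxy)phenyl]-1,4-bis[4-(benzyloxy)phenyl]-3-methylbutan-2-one | O=C(Cc1ccc(OCc2ccccc2)cc1)[C@@H](C)[C@H](c1ccc(OCc2ccccc2)cc1)c1c(OCc2ccccc2)cc(OCOC)cc1OCc1ccccc1 | intermediate
15 | (3S,4R)-4-[2,6-bis(benzyloxy)-4-(methoxymethoxy)phenyl]-2-[4-(benzyloxy)benzyl]-4-[4-(benzyloxy)phenyl]-3-methylbut-1-ene | C=C(Cc1ccc(OCc2ccccc2)cc1)[C@@H](C)[C@H](c1ccc(OCc2ccccc2)cc1)c1c(OCc2ccccc2)cc(OCOC)cc1OCc1ccccc1 | intermediate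
16 | 9-{(2S,3R,4R)-4-[2,6-bis(benzyloxy)-4-(methoxymethoxy)phenyl]-2-[4-(benzyloxy)benzyl]-4-[4-(benzyloxy)phenyl]-3-methylbutyl}-9-borabicyclo[3.3.1]nonane | COCOc1cc(OCc2ccccc2)c([C@@H](c2ccc(OCc3ccccc3)cc2)[C@H](C)[C@@H](CB2C3CCCC2CCC3)Cc2ccc(OCc3ccccc3)cc2)c(OCc2ccccc2)c1 | intermediate
17 | (2S,3S,4R)-4-[2,6-bis(benzyloxy)-4-(methoxymethoxy)phenyl]-2-[4-(benzyloxy)benzyl]-4-[4-(benzyloxy)phenyl]-3-methylbutan-1-ol | COCOc1cc(OCc2ccccc2)c([C@@H](c2ccc(OCc3ccccc3)cc2)[C@H](C)[C@@H](CO)Cc2ccc(OCc3ccccc3)cc2)c(OCc2ccccc2)c1 | intermediate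
18 | (2S,3S,4R)-4-[2,6-bis(benzyloxy)-4-(methoxymethoxy)phenyl]-2-[4-(benzyloxy)benzyl]-4-[4-(benzyloxy)phenyl]-3-methylbutyl 4-methylbenzenesulfonate | COCOc1cc(OCc2ccccc2)c([C@@H](c2ccc(OCc3ccccc3)cc2)[C@H](C)[C@@H](COS(=O)(=O)c2ccc(C)cc2)Cc2ccc(OCc3ccccc3)cc2)c(OCc2ccccc2)c1 | intermediate
19 | 1,3-bis(benzyloxy)-2-{(1R,2R,3S)-1,4-bis[4-(benzyloxy)phenyl]-2,3-dimethylbutyl}-5-(methoxymethoxy)benzene | COCOc1cc(OCc2ccccc2)c([C@@H](c2ccc(OCc3ccccc3)cc2)[C@H](C)[C@@H](C)Cc2ccc(OCc3ccccc3)cc2)c(OCc2ccccc2)c1 | intermediate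
20 | 3,5-bis(benzyloxy)-4-{(1R,2R,3S)-1,4-bis[4-(benzyloxy)phenyl]-2,3-dimethylbutyl}phenol | Oc1cc(OCc2ccccc2)c([C@@H](c2ccc(OCc3ccccc3)cc2)[C@H](C)[C@@H](C)Cc2ccc(OCc3ccccc3)cc2)c(OCc2ccccc2)c1 | intermediate
21 | 3,5-bis(benzyloxy)-4-{(1R,2R,3S)-1,4-bis[4-(benzyloxy)phenyl]-2,3-dimethylbutyl}-2-bromophenol | Oc1cc(OCc2ccccc2)c([C@@H](c2ccc(OCc3ccccc3)cc2)[C@H](C)[C@@H](C)Cc2ccc(OCc3ccccc3)cc2)c(OCc2ccccc2)c1Br | intermediate
22 | [3,5-bis(benzyloxy)-4-{(1R,2R,3S)-1,4-bis[4-(benzyloxy)phenyl]-2,3-dimethylbutyl}-2-bromophenoxy]trimethylsilane | C[Si](C)(C)Oc1cc(OCc2ccccc2)c([C@@H](c2ccc(OCc3ccccc3)cc2)[C@H](C)[C@@H](C)Cc2ccc(OCc3ccccc3)cc2)c(OCc2ccccc2)c1Br | intermediate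
23 | {2,4-bis(benzyloxy)-3-{(1R,2R,3S)-1,4-bis[4-(benzyloxy)phenyl]-2,3-dimethylbutyl}-6-[(trimethylsilyl)oxy]phenyl}lithium | C[Si](C)(C)Oc1cc(OCc2ccccc2)c([C@@H](c2ccc(OCc3ccccc3)cc2)[C@H](C)[C@@H](C)Cc2ccc(OCc3ccccc3)cc2)c(OCc2ccccc2)c1[Li] | intermediate
24 | lithium 3,5-bis(benzyloxy)-4-{(1R,2R,3S)-1,4-bis[4-(benzyloxy)phenyl]-2,3-dimethylbutyl}-2-(trimethylsilyl)phenolate | [Li+].[O-]c1cc(OCc2ccccc2)c([C@@H](c2ccc(OCc3ccccc3)cc2)[C@H](C)[C@@H](C)Cc2ccc(OCc3ccccc3)cc2)c(OCc2ccccc2)c1[Si](C)(C)C | intermediate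
25 | 3,5-bis(benzyloxy)-4-{(1R,2R,3S)-1,4-bis[4-(benzyloxy)phenyl]-2,3-dimethylbutyl}-2-(trimethylsilyl)phenyl trifluoromethanesulfonate | C[Si](C)(C)c1c(OS(=O)(=O)C(F)(F)F)cc(OCc2ccccc2)c([C@@H](c2ccc(OCc3ccccc3)cc2)[C@H](C)[C@@H](C)Cc2ccc(OCc3ccccc3)cc2)c1OCc1ccccc1 | intermediate
26 | 3-(4-methoxyphenyl)propanoic acid | COc1ccc(CCC(=O)O)cc1 | starting material
27 | 3,5-bis(benzyloxy)-4-{(1R,2R,3S)-1,4-bis[4-(benzyloxy)phenyl]-2,3-dimethylbutyl}-1,2-didehydrobenzene (aryne) | C1#CC(OCc2ccccc2)=C([C@@H](c2ccc(OCc3ccccc3)cc2)[C@H](C)[C@@H](C)Cc2ccc(OCc3ccccc3)cc2)C(OCc2ccccc2)=C1 | intermediate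
28 | caesium 2,4-bis(benzyloxy)-3-{(1R,2R,3S)-1,4-bis[4-(benzyloxy)phenyl]-2,3-dimethylbutyl}-6-{[3-(4-methoxyphenyl)propanoyl]oxy}benzenide | [Cs+].COc1ccc(CCC(=O)Oc2cc(OCc3ccccc3)c([C@@H](c3ccc(OCc4ccccc4)cc3)[C@H](C)[C@@H](C)Cc3ccc(OCc4ccccc4)cc3)c(OCc3ccccc3)[c-]2)cc1 | intermediate
29 | 1-{2,4-bis(benzyloxy)-3-{(1R,2R,3S)-1,4-bis[4-(benzyloxy)phenyl]-2,3-dimethylbutyl}-6-hydroxyphenyl}-3-(4-methoxyphenyl)propan-1-one | COc1ccc(CCC(=O)c2c(O)cc(OCc3ccccc3)c([C@@H](c3ccc(OCc4ccccc4)cc3)[C@H](C)[C@@H](C)Cc3ccc(OCc4ccccc4)cc3)c2OCc2ccccc2)cc1 | intermediate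
30 | 1-{3-[(1R,2R,3S)-1,4-bis(4-hydroxyphenyl)-2,3-dimethylbutyl]-2,4,6-trihydroxyphenyl}-3-(4-methoxyphenyl)propan-1-one | COc1ccc(CCC(=O)c2c(O)cc(O)c([C@@H](c3ccc(O)cc3)[C@H](C)[C@@H](C)Cc3ccc(O)cc3)c2O)cc1 | target

Total steps: 17. Longest linear sequence: 17 steps (1 → 30); 2, 6, 12 and 26 are bought and enter in steps 1, 4, 8 and 16.

Steps most likely to fail

1. Step 16 (aryne insertion). The aryl anion may be protonated before the acyl group has moved, leaving only the aryl ester, or the hindered aryne may be consumed by fluoride or by the product phenoxide before the carboxylate captures it. The fallback builds the ketone without an aryne, setting out from bromophenol 21 and rejoining the route at target 30. O-Benzylation of 21 (BnBr, K2CO3, DMF) gives 1,3,5-tris(benzyloxy)-2-bromo-4-{(1R,2R,3S)-1,4-bis[4-(benzyloxy)phenyl]-2,3-dimethylbutyl}benzene F1. Acid 26 is converted (1,1'-carbonyldiimidazole, then MeNH(OMe)·HCl) into N-methoxy-3-(4-methoxyphenyl)-N-methylpropanamide F2. Bromine–lithium exchange on F1 (n-BuLi, THF, −78 °C) and addition of the aryllithium to F2 (Weinreb ketone synthesis) should give 3-(4-methoxyphenyl)-1-{2,4,6-tris(benzyloxy)-3-{(1R,2R,3S)-1,4-bis[4-(benzyloxy)phenyl]-2,3-dimethylbutyl}phenyl}propan-1-one F3. Hydrogenolysis of F3 (H2, Pd/C, EtOAc/MeOH) removes five benzyl groups and gives 30.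

2. Step 10 (hydroboration). Facial selectivity may be poor if a conformer with the C2' methyl group near the alkene competes, which would lead to the C3' epimer. The fallback sets C3' under catalyst control, setting out from ketone 14 and rejoining at 19. Deprotonation of 14 at benzylic C4' and O-triflation (KN(SiMe3)2, PhNTf2, THF, −78 °C) should give (1Z,3S,4R)-4-[2,6-bis(benzyloxy)-4-(methoxymethoxy)phenyl]-1,4-bis[4-(benzyloxy)phenyl]-3-methylbut-1-en-2-yl trifluoromethanesulfonate F4. Iron-catalysed cross-coupling with MeMgBr (Fe(acac)3 cat., THF, −30 °C) replaces triflate by methyl with retention and gives (1E,3S,4R)-4-[2,6-bis(benzyloxy)-4-(methoxymethoxy)phenyl]-1,4-bis[4-(benzyloxy)phenyl]-2,3-dimethylbut-1-ene F5. Asymmetric hydrogenation of this aryl-conjugated trisubstituted alkene with a cationic iridium phosphine–oxazoline catalyst, [Ir(cod)(L)][B(C6H3(CF3)2)4], in CH2Cl2 under H2 then gives 19; the ligand antipode is chosen by trying both on F5, and benzyl ethers are not cleaved by this homogeneous catalyst.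

3. Step 4 (rhodium-catalysed arylation). Insertion of the arylrhodium species at C4 beside the 5-benzyloxy group may be slow, so that protodeboronation of 6 outruns addition, or enantioselectivity may erode on this electron-rich coumarin. The fallback forms the C4–aryl bond by condensation and sets C1' by reduction, setting out from phloroglucinol 1 and rejoining at 7. Pechmann condensation of 1 with ethyl 3-[4-(benzyloxy)phenyl]-3-oxopropanoate F6 (CF3CO2H, rt) gives 4-[4-(benzyloxy)phenyl]-5,7-dihydroxy-2H-chromen-2-one F7. Selective 7-O-alkylation (MOMCl, K2CO3, acetone) gives 4-[4-(benzyloxy)phenyl]-5-hydroxy-7-(methoxymethoxy)-2H-chromen-2-one F8, and benzylation (BnBr, Cs2CO3, DMF, 60 °C) gives 5-(benzyloxy)-4-[4-(benzyloxy)phenyl]-7-(methoxymethoxy)-2H-chromen-2-one F9. Copper hydride-catalysed asymmetric 1,4-reduction of F9 (Cu(OAc)2, DTBM-SEGPHOS of the antipode that delivers the 4R centre, (EtO)2MeSiH, t-BuOH, toluene) then gives 7.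

Further compounds
F1 | step 16 | 1,3,5-tris(benzyloxy)-2-bromo-4-{(1R,2R,3S)-1,4-bis[4-(benzyloxy)phenyl]-2,3-dimethylbutyl}benzene | Brc1c(OCc2ccccc2)cc(OCc2ccccc2)c([C@@H](c2ccc(OCc3ccccc3)cc2)[C@H](C)[C@@H](C)Cc2ccc(OCc3ccccc3)cc2)c1OCc1ccccc1
F2 | step 16 | N-methoxy-3-(4-methoxyphenyl)-N-methylpropanamide | COc1ccc(CCC(=O)N(C)OC)cc1
F3 | step 16 | 3-(4-methoxyphenyl)-1-{2,4,6-tris(benzyloxy)-3-{(1R,2R,3S)-1,4-bis[4-(benzyloxy)phenyl]-2,3-dimethylbutyl}phenyl}propan-1-one | COc1ccc(CCC(=O)c2c(OCc3ccccc3)cc(OCc3ccccc3)c([C@@H](c3ccc(OCc4ccccc4)cc3)[C@H](C)[C@@H](C)Cc3ccc(OCc4ccccc4)cc3)c2OCc2ccccc2)cc1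
F4 | step 10 | (1Z,3S,4R)-4-[2,6-bis(benzyloxy)-4-(methoxymethoxy)phenyl]-1,4-bis[4-(benzyloxy)phenyl]-3-methylbut-1-en-2-yl trifluoromethanesulfonate | O=S(=O)(O/C(=C\c1ccc(OCc2ccccc2)cc1)[C@@H](C)[C@H](c1ccc(OCc2ccccc2)cc1)c1c(OCc2ccccc2)cc(OCOC)cc1OCc1ccccc1)C(F)(F)F
F5 | step 10 | (1E,3S,4R)-4-[2,6-bis(benzyloxy)-4-(methoxymethoxy)phenyl]-1,4-bis[4-(benzyloxy)phenyl]-2,3-dimethylbut-1-ene | C/C(=C\c1ccc(OCc2ccccc2)cc1)[C@@H](C)[C@H](c1ccc(OCc2ccccc2)cc1)c1c(OCc2ccccc2)cc(OCOC)cc1OCc1ccccc1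
F6 | step 4 | ethyl 3-[4-(benzyloxy)phenyl]-3-oxopropanoate | CCOC(=O)CC(=O)c1ccc(OCc2ccccc2)cc1
F7 | step 4 | 4-[4-(benzyloxy)phenyl]-5,7-dihydroxy-2H-chromen-2-one | O=c1cc(-c2ccc(OCc3ccccc3)cc2)c2c(O)cc(O)cc2o1
F8 | step 4 | 4-[4-(benzyloxy)phenyl]-5-hydroxy-7-(methoxymethoxy)-2H-chromen-2-one | O=c1cc(-c2ccc(OCc3ccccc3)cc2)c2c(O)cc(OCOC)cc2o1
F9 | step 4 | 5-(benzyloxy)-4-[4-(benzyloxy)phenyl]-7-(methoxymethoxy)-2H-chromen-2-one | O=c1cc(-c2ccc(OCc3ccccc3)cc2)c2c(OCc3ccccc3)cc(OCOC)cc2o1
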